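## Retrosynthetic overview

1. Labels: oxolane numbering of the target (O1, C2 = aryl carbon, C3 = carbinol carbon carrying C9H2OH, C4 = benzyl carbon, C5 = ring CH2). The same labels are kept for the corresponding atoms of the open-chain intermediates.
2. C4–benzyl bond: benzyl chloride 1 + oxalacetate enolate 2 ⇒ racemic, configurationally labile α-keto diester 3.
3. Key C2–C3 bond (carbonyl carbon to carbonyl carbon): acyl anion equivalent from aldehyde 4 + ketone of 3 ⇒ 5; a dynamic kinetic resolution sets C3 and C4 together.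
4. Global reduction 5 ⇒ open-chain tetraol 6; the only ring (oxolane) is formed after that by O1–C2 closure, 6 ⇒ 7, which sets C2.
5. Debenzylation 7 ⇒ target 8.

Assumption: 1, 2, 4 and both enantiomers of the triazolium precatalyst are taken as catalogue reagents.

## Route

Step 1
Reactants: 1 4-(benzyloxy)-3-methoxybenzyl chloride; 2 diethyl oxalacetate sodium salt (sodium enolate of diethyl 2-oxobutanedioate)
Product: 3 diethyl (2RS)-2-[4-(benzyloxy)-3-methoxybenzyl]-3-oxobutanedioate (racemic)
Conditions: 2 (1.3 equiv), NaI (10 mol %), DMF, 50 °C; aq. NH4Cl work-up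
Reagents that add atoms: none
Why: C-alkylation of the stabilised oxalacetate enolate by a reactive p-alkoxybenzyl chloride with Finkelstein activation (enolate alkylation), a known entry to 3-substituted 2-oxosuccinates; the new centre is made racemic on purpose because it stays labile until step 2.

Step 2
Reactants: 3 diethyl (2RS)-2-[4-(benzyloxy)-3-methoxybenzyl]-3-oxobutanedioate; 4 4-(benzyloxy)-3-methoxybenzaldehyde (O-benzylvanillin)
Product: 5 diethyl (2R,3R)-2-[4-(benzyloxy)-3-methoxybenzoyl]-3-[4-(benzyloxy)-3-methoxybenzyl]-2-hydroxybutanedioate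
Conditions: (5aR,10bS)-2-(pentafluorophenyl)-5a,10b-dihydro-4H,6H-indeno[2,1-b][1,2,4]triazolo[4,3-d][1,4]oxazin-2-ium tetrafluoroborate (15 mol %), K2CO3 (1.0 equiv), 4 Å MS, MTBE, 0 °C → rt
Reagents that add atoms: none
Why: Proposed new method: a chiral-triazolium (NHC) dynamic kinetic asymmetric cross-benzoin, in which the carbene turns the aldehyde carbon of 4 into an acyl anion equivalent that attacks the ketone carbon of 3, extending the known NHC-catalysed dynamic kinetic cross-benzoin of racemic β-halo α-keto esters and the enantioselective aldehyde–α-keto ester cross-benzoin to a β-ester-substituted keto ester; the C–H between ketone and ester of 3 racemises quickly through the enolate under K2CO3, the catalyst directs addition to the Re face of the ketone (carbinol centre R), and a Felkin–Anh transition state with the CO2Et of the stereocentre antiperiplanar to the nucleophile and the benzyl group inside makes (R)-3 the fast-reacting enantiomer (benzyl centre R), after which that centre is no longer acidic and holds its configuration.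

Step 3
Reactants: 5 diethyl (2R,3R)-2-[4-(benzyloxy)-3-methoxybenzoyl]-3-[4-(benzyloxy)-3-methoxybenzyl]-2-hydroxybutanedioate
Product: 6 (2S,3S)-3-[4-(benzyloxy)-3-methoxybenzyl]-2-{(RS)-[4-(benzyloxy)-3-methoxyphenyl](hydroxy)methyl}butane-1,2,4-triol (mixture of C2 epimers)
Conditions: LiAlH4 (6 equiv), THF, 0 °C → rt; aq. potassium sodium tartrate work-up
Reagents that add atoms: none
Why: Exhaustive hydride reduction of the aryl ketone and both esters (LiAlH4 reduction) leaves C3 and C4 untouched (the CIP descriptors change only because the substituents change); the C2 epimer ratio does not matter because step 4 is stereoconvergent.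

Step 4
Reactants: 6 (2S,3S)-3-[4-(benzyloxy)-3-methoxybenzyl]-2-{(RS)-[4-(benzyloxy)-3-methoxyphenyl](hydroxy)methyl}butane-1,2,4-triol
Product: 7 (2R,3S,4S)-4-[4-(benzyloxy)-3-methoxybenzyl]-2-[4-(benzyloxy)-3-methoxyphenyl]-3-(hydroxymethyl)oxolan-3-ol
Conditions: (1S)-(+)-10-camphorsulfonic acid (10 mol %), CH2Cl2/THF 5:1, 4 Å MS, 0 °C → rt; Et3N quench
Reagents that add atoms: none
Why: Acid-catalysed cyclodehydration (SN1-type benzylic etherification, as in the acid cyclisation of 7-hydroxysecoisolariciresinol to lariciresinol): both C2 epimers ionise to the same p-benzyloxybenzyl cation, only the C5 hydroxyl can close a five-membered ring, and closure puts the aryl group on the face opposite the cis-disposed C3–CH2OH and C4–benzyl groups, which gives 2R.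

Step 5
Reactants: 7 (2R,3S,4S)-4-[4-(benzyloxy)-3-methoxybenzyl]-2-[4-(benzyloxy)-3-methoxyphenyl]-3-(hydroxymethyl)oxolan-3-ol
Product: 8 (2R,3S,4S)-2-(4-hydroxy-3-methoxyphenyl)-4-(4-hydroxy-3-methoxybenzyl)-3-(hydroxymethyl)oxolan-3-ol (target, CNP0180506.2)
Conditions: H2 (1 atm), 10% Pd/C, EtOAc/EtOH 1:1, rt, stopped after 2 equiv H2
Reagents that add atoms: none
Why: Hydrogenolysis of the two aryl benzyl ethers, which are cleaved much faster than the cyclic benzylic C2–O1 bond; no stereocentre is touched.

## Compound list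

1 | 4-(benzyloxy)-3-methoxybenzyl chloride | COc1cc(CCl)ccc1OCc1ccccc1 | starting material
2 | diethyl oxalacetate sodium salt (sodium enolate of diethyl 2-oxobutanedioate) | CCOC(=O)C=C([O-])C(=O)OCC.[Na+] | starting material
3 | diethyl (2RS)-2-[4-(benzyloxy)-3-methoxybenzyl]-3-oxobutanedioate | CCOC(=O)C(=O)C(Cc1ccc(OCc2ccccc2)c(OC)c1)C(=O)OCC | intermediate
4 | 4-(benzyloxy)-3-methoxybenzaldehyde | COc1cc(C=O)ccc1OCc1ccccc1 | starting material
5 | diethyl (2R,3R)-2-[4-(benzyloxy)-3-methoxybenzoyl]-3-[4-(benzyloxy)-3-methoxybenzyl]-2-hydroxybutanedioate | COc1cc(C[C@@H](C(=O)OCC)[C@](O)(C(=O)OCC)C(=O)c2ccc(OCc3ccccc3)c(OC)c2)ccc1OCc1ccccc1 | intermediate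
6 | (2S,3S)-3-[4-(benzyloxy)-3-methoxybenzyl]-2-{(RS)-[4-(benzyloxy)-3-methoxyphenyl](hydroxy)methyl}butane-1,2,4-triol | COc1cc(C[C@@H](CO)[C@](O)(CO)C(O)c2ccc(OCc3ccccc3)c(OC)c2)ccc1OCc1ccccc1 | intermediate
7 | (2R,3S,4S)-4-[4-(benzyloxy)-3-methoxybenzyl]-2-[4-(benzyloxy)-3-methoxyphenyl]-3-(hydroxymethyl)oxolan-3-ol | COc1cc(C[C@H]2CO[C@H](c3ccc(OCc4ccccc4)c(OC)c3)[C@@]2(O)CO)ccc1OCc1ccccc1 | intermediate
8 | (2R,3S,4S)-2-(4-hydroxy-3-methoxyphenyl)-4-(4-hydroxy-3-methoxybenzyl)-3-(hydroxymethyl)oxolan-3-ol | COc1cc(C[C@H]2CO[C@H](c3ccc(O)c(OC)c3)[C@@]2(O)CO)ccc1O | target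

## Step count and risks

Total steps: 5. Longest linear sequence: 5 steps (1 + 2 → 3 → 5 → 6 → 7 → 8).

**Step 2 (highest risk).** The keto diester 3 may sit largely as its enolate, the Felkin preference between CO2Et and benzyl may be too small for a good diastereomer ratio, and the sense of induction of the catalyst is not known for this substrate class (the (5aS,10bR) antipode is used if the first run gives the mirror-image carbinol). Fallback, setting out from 2 and 4 and returning at 6: the benzyl centre is taken out of the catalytic step and made afterwards by lactone alkylation.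
- Neutralising 2 with AcOH (1 equiv) frees diethyl 2-oxobutanedioate F1, which has no stereocentre next to the ketone.
- The same triazolium-catalysed cross-benzoin with 4 then only has to set the carbinol centre and gives diethyl (2R)-2-[4-(benzyloxy)-3-methoxybenzoyl]-2-hydroxybutanedioate F2.
- NaBH4 (EtOH, −20 °C) reduces the aryl ketone and the new hydroxyl closes onto the CH2CO2Et arm in the same pot, giving ethyl (2RS,3R)-2-[4-(benzyloxy)-3-methoxyphenyl]-3-hydroxy-5-oxooxolane-3-carboxylate F3.
- The dianion of F3 (LiN(iPr)2 2.2 equiv, THF/DMPU, −78 °C) is benzylated with 1 anti to the lithium alkoxide (Fráter–Seebach-type alkylation), giving ethyl (2RS,3R,4R)-4-[4-(benzyloxy)-3-methoxybenzyl]-2-[4-(benzyloxy)-3-methoxyphenyl]-3-hydroxy-5-oxooxolane-3-carboxylate F4.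
- LiAlH4 (THF) opens and reduces F4 to 6.

**Step 4.** The benzylic cation can also be trapped by the electron-rich benzyl ring (aryltetralin formation) or trigger a pinacol-type shift from the neighbouring tertiary carbinol, and the C2 ratio rests on substrate control. Fallback, setting out from 6 and returning at 8: the order of the last two operations is reversed so that ring closure runs through a p-quinone methide instead of a free cation.
- Hydrogenolysis of 6 (H2, 10% Pd/C, EtOAc, rt) gives (2S,3S)-3-(4-hydroxy-3-methoxybenzyl)-2-[(RS)-hydroxy(4-hydroxy-3-methoxyphenyl)methyl]butane-1,2,4-triol F5.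
- In NaOAc/AcOH buffer (pH 4–5, MeCN/H2O, 40 °C) the free p-hydroxybenzylic alcohol of F5 loses water to the quinone methide, and intramolecular oxa-1,6-addition of the C5 hydroxyl, again trans to the CH2OH and benzyl groups, gives 8 directly.

**Step 1.** O-alkylation and dialkylation of the ambident enolate can lower the yield of 3. Fallback, setting out from 4 and returning at 3: the keto diester is built by a crossed Claisen condensation instead.
- Horner–Wadsworth–Emmons olefination of 4 (triethyl phosphonoacetate, NaH, THF) gives ethyl (E)-3-[4-(benzyloxy)-3-methoxyphenyl]prop-2-enoate F6.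
- Conjugate reduction (NaBH4, NiCl2·6H2O, EtOH, 0 °C; benzyl ether retained) gives ethyl 3-[4-(benzyloxy)-3-methoxyphenyl]propanoate F7.
- Crossed Claisen condensation of F7 with diethyl oxalate (NaOEt, EtOH/Et2O, rt) gives 3.

## Further compounds

F1 | step 2 | diethyl 2-oxobutanedioate | CCOC(=O)CC(=O)C(=O)OCC
F2 | step 2 | diethyl (2R)-2-[4-(benzyloxy)-3-methoxybenzoyl]-2-hydroxybutanedioate | CCOC(=O)C[C@](O)(C(=O)OCC)C(=O)c1ccc(OCc2ccccc2)c(OC)c1
F3 | step 2 | ethyl (2RS,3R)-2-[4-(benzyloxy)-3-methoxyphenyl]-3-hydroxy-5-oxooxolane-3-carboxylate | CCOC(=O)[C@@]1(O)CC(=O)OC1c2ccc(OCc3ccccc3)c(OC)c2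
F4 | step 2 | ethyl (2RS,3R,4R)-4-[4-(benzyloxy)-3-methoxybenzyl]-2-[4-(benzyloxy)-3-methoxyphenyl]-3-hydroxy-5-oxooxolane-3-carboxylate | CCOC(=O)[C@@]1(O)[C@@H](Cc2ccc(OCc3ccccc3)c(OC)c2)C(=O)OC1c4ccc(OCc5ccccc5)c(OC)c4
F5 | step 4 | (2S,3S)-3-(4-hydroxy-3-methoxybenzyl)-2-[(RS)-hydroxy(4-hydroxy-3-methoxyphenyl)methyl]butane-1,2,4-triol | COc1cc(C[C@@H](CO)[C@](O)(CO)C(O)c2ccc(O)c(OC)c2)ccc1O
F6 | step 1 | ethyl (E)-3-[4-(benzyloxy)-3-methoxyphenyl]prop-2-enoate | CCOC(=O)/C=C/c1ccc(OCc2ccccc2)c(OC)c1
F7 | step 1 | ethyl 3-[4-(benzyloxy)-3-methoxyphenyl]propanoate | CCOC(=O)CCc1ccc(OCc2ccccc2)c(OC)c1
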